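## Retrosynthetic overview

1. Drimane numbering is used: ring A = C1–C5 + C10, ring B = C5–C10, C11 = the CH2 on C9, C12 = the exocyclic methylene carbon on C8. Late disconnections are the HMG ester C–O bond (acid from (R)-mevalonolactone) and the epoxyquinone, which goes back through a quinone monoketal to a phenol.
2. The arene is joined by C9–C11 benzylation of a C8–C9 enolate, and C8=C12 comes from methylenation of the C8 ketone.
3. Rings A and B are formed together by an enantioselective intramolecular Diels–Alder reaction of an acyclic, achiral trienal. The enabling feature: ring B is a six-membered carbocycle whose sp2 carbon C8 is a masked ketone flanked by C7 and C9. Written as its C8–C9 silyl enol ether, ring B is a Diels–Alder cyclohexene (diene C7=C8(OSi)–C9=C10, dienophile C5=C6), and because C5–C10 is the bond shared with ring A, the chain C1–C2–C3–C4 is the tether.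
4. A formyl group on C6 activates the dienophile for a chiral boron Lewis acid and is then removed by decarbonylation. Quaternary C4 makes the enal non-enolisable and favours folding.
5. Order of ring formation: rings A and B at once (step 7), arene attached (step 11) and dearomatised (step 14), oxirane closed last (step 15). C9 is relayed from C10 by equilibration, the epoxide is set by reagent control, and the HMG centre is bought.

Key step: step 7

Remark (assumption): of the two external control elements, the diphenylprolinol-derived oxazaborolidinium cation (step 7), available in both hands, is defined as the enantiomer that gives 12. The antipode written for the second element, L-(+)-diisopropyl tartrate (step 15), is that expected from the usual binding models to deliver the required face; it is available as its mirror image, so the sense of induction can be corrected without changing the route.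

## Route

Step 1
Reactants: 1 isobutyronitrile; 2 5-iodopent-1-yne
Product: 4 2,2-dimethylhept-6-ynenitrile, via lithiated isobutyronitrile 3 (not isolated)
Conditions: LiN(iPr)2, THF, −78 °C; then 2, −78 → 0 °C
Reagents that add atoms: none
Why: SN2 alkylation of a tertiary nitrile-stabilised carbanion by a primary iodide builds quaternary C4 with both methyl groups, C-alkylation being expected to outrun proton transfer from the remote alkyne.

Step 2
Reactants: 4 2,2-dimethylhept-6-ynenitrile
Product: 6 2,2-dimethylhept-6-ynal, via N-aluminio aldimine 5 (not isolated)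
Conditions: iBu2AlH, CH2Cl2, −78 → 0 °C; then 1 M HCl, 0 °C
Reagents that add atoms: water, O
Why: Partial hydride reduction of a hindered nitrile stops at the N-aluminio aldimine, which hydrolyses to the neopentyl aldehyde (C5).

Step 3
Reactants: 6 2,2-dimethylhept-6-ynal
Product: 7 3,3-dimethyloct-1-en-7-yne
Conditions: Ph3PCH3Br, KOtBu, THF, 0 °C → rt
Reagents that add atoms: methyltriphenylphosphonium bromide, C[P+](c1ccccc1)(c1ccccc1)c1ccccc1.[Br-]
Why: Wittig methylenation of a non-enolisable aldehyde gives a vinyl group that stands in for the enal during the organoaluminium step.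

Step 4
Reactants: 7 3,3-dimethyloct-1-en-7-yne
Product: 9 (E)-4,8,8-trimethyldeca-3,9-dien-2-one, via alkenylalane 8 (not isolated)
Conditions: Me3Al, Cp2ZrCl2 (0.25 equiv), CH2Cl2, 0 °C → rt; excess Me3Al removed in vacuo; AcCl, CH2Cl2, −30 → 0 °C
Reagents that add atoms: trimethylaluminium, C[Al](C)C; acetyl chloride, CC(=O)Cl
Why: Zirconium-catalysed syn carboalumination (Negishi) puts methyl on the internal carbon (C10) and aluminium on C9, and acylation of the alkenylalane with retention gives the E-enone with the tether trans to C8.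

Step 5
Reactants: 9 (E)-4,8,8-trimethyldeca-3,9-dien-2-one
Product: 10 (2E,8E)-4,4,8-trimethyl-10-oxoundeca-2,8-dienal
Conditions: crotonaldehyde (5 equiv), second-generation Hoveyda–Grubbs catalyst RuCl2(=CH-C6H4-2-OiPr)(H2IMes) (5 mol%), CH2Cl2, 40 °C
Reagents that add atoms: crotonaldehyde, C/C=C/C=O
Why: Olefin cross-metathesis of the hindered terminal vinyl group with excess enal should give the E-enal (C6 and the formyl carbon), the trisubstituted enone alkene being inert.

Step 6
Reactants: 10 (2E,8E)-4,4,8-trimethyl-10-oxoundeca-2,8-dienal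
Product: 11 (2E,8E)-10-[(tert-butyldimethylsilyl)oxy]-4,4,8-trimethylundeca-2,8,10-trienal
Conditions: TBSOTf, Et3N, CH2Cl2, −78 → 0 °C
Reagents that add atoms: tert-butyldimethylsilyl trifluoromethanesulfonate, CC(C)(C)[Si](C)(C)OS(=O)(=O)C(F)(F)F
Why: Soft enolisation silylates the ketone oxygen and removes a proton from the methyl group (C7) to give the cross-conjugated 2-silyloxy diene, while the enal cannot enolise because C4 is quaternary.

Step 7
Reactants: 11 (2E,8E)-10-[(tert-butyldimethylsilyl)oxy]-4,4,8-trimethylundeca-2,8,10-trienal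
Product: 12 (1S,4aS,8aS)-3-[(tert-butyldimethylsilyl)oxy]-4a,8,8-trimethyl-1,2,4a,5,6,7,8,8a-octahydronaphthalene-1-carbaldehyde (drimane numbering: trans-fused; 10β-methyl; 5α-H; 6α-formyl)
Conditions: 3,3-diphenyl-1-(o-tolyl)tetrahydro-1H,3H-pyrrolo[1,2-c][1,3,2]oxazaborole protonated with Tf2NH (20 mol%; catalyst enantiomer chosen for 12), CH2Cl2 (0.01 M), −78 → −20 °C; Et3N quench
Reagents that add atoms: none
Why: The boron cation binds the formyl oxygen and lowers the LUMO of the (E)-enal, and a concerted but asynchronous intramolecular [4+2] cycloaddition (intramolecular Diels–Alder reaction) follows in which C5–C10 forms ahead of C6–C7. The closest known reaction type is the oxazaborolidinium-catalysed enantioselective intramolecular Diels–Alder reaction of (E)-2,7,9-trienals, together with intermolecular additions of 2-silyloxy-1,3-dienes under the same catalysts. Ring B (C5–C6–C7–C8–C9–C10) closes as the cyclohexene of the cycloaddition and ring A (C1–C5 plus C10) closes in the fused (type 1) mode as a six-membered chair through the C5–C10 bond, with the chain C1–C4 as an anti tether. The trans ring fusion (C10 methyl β, C5 hydrogen α) follows from the endo position of the boron-bound formyl group combined with the E geometry of the enal and of C9=C10 (tether outside, methyl inside), and the C6 centre (formyl α, erased in step 8) from suprafacial addition to the E-alkene. The absolute configuration at C5 and C10 is set by the catalyst, whose aryl groups screen one face of the bound s-trans enal so that C10 bonds to the Si face of C5 (C4 > C6 > H). The step needs endo and facial selectivity over intermolecular Mukaiyama-type addition, which low temperature, high dilution and the tether secure, while the C8 silyloxy group keeps the diene s-cis despite the inside methyl, the C4 gem-dimethyl group favours the folded conformer, and the product retains the C8=C9 silyl enol ether that fixes the regiochemistry of step 11.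

Step 8
Reactants: 12 the decalin aldehyde
Product: 13 tert-butyldimethyl{[(4aS,8aS)-5,5,8a-trimethyl-3,4,4a,5,6,7,8,8a-octahydronaphthalen-2-yl]oxy}silane
Conditions: RhCl(PPh3)3 (1.1 equiv), PhMe, 110 °C
Reagents that add atoms: none
Why: Tsuji–Wilkinson decarbonylation (formyl C–H oxidative addition, CO extrusion, C–H reductive elimination) removes the activating group under neutral conditions that the silyl enol ether tolerates.

Step 9
Reactants: 14 methyl 3-hydroxy-4-methylbenzoate
Product: 15 methyl 3-[(diethylcarbamoyl)oxy]-4-methylbenzoate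
Conditions: Et2NCOCl, K2CO3, MeCN, reflux
Reagents that add atoms: N,N-diethylcarbamoyl chloride, CCN(CC)C(Cl)=O
Why: O-Carbamoylation gives a phenol protecting group that withstands radical bromination, fluoride, methoxide and the methylenation reagent but is cleaved by LiAlH4.

Step 10
Reactants: 15 methyl 3-[(diethylcarbamoyl)oxy]-4-methylbenzoate
Product: 16 methyl 4-(bromomethyl)-3-[(diethylcarbamoyl)oxy]benzoate
Conditions: N-bromosuccinimide, AIBN (cat.), PhCF3, 85 °C
Reagents that add atoms: N-bromosuccinimide, BrN1C(=O)CCC1=O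
Why: Wohl–Ziegler radical bromination at the only benzylic methyl group.

Step 11
Reactants: 13 the decalin silyl enol ether; 16 methyl 4-(bromomethyl)-3-[(diethylcarbamoyl)oxy]benzoate
Product: 19 methyl 3-[(diethylcarbamoyl)oxy]-4-{[(1R,4aS,8aS)-5,5,8a-trimethyl-2-oxodecahydronaphthalen-1-yl]methyl}benzoate (9β-benzyl; 9α-H), via sulfonium enolate 17 (not isolated), via 9-epi ketone 18 (not isolated)
Conditions: TASF [(Me2N)3S+ Me3SiF2−], 16, THF, −78 → −20 °C; aqueous work-up; NaOMe (cat.), MeOH, rt
Reagents that add atoms: none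
Why: Fluoride cleavage of the silyl enol ether gives the regiodefined C8–C9 enolate, which is C-benzylated at C9 (expected first from the α face, anti to the angular methyl), and methoxide then equilibrates C9 through the enolate to the equatorial 9β-benzyl ketone with 9α-H, the expected thermodynamic epimer.

Step 12
Reactants: 19 the 9β-benzyl ketone
Product: 20 methyl 3-[(diethylcarbamoyl)oxy]-4-{[(1S,4aS,8aS)-5,5,8a-trimethyl-2-methylidenedecahydronaphthalen-1-yl]methyl}benzoate
Conditions: Zn, CH2Br2, TiCl4, THF, 0 °C (reagent aged); then 19, CH2Cl2, rt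
Reagents that add atoms: dibromomethane, BrCBr
Why: Takai–Lombardo methylenation is non-basic, so the C9 configuration is kept, and it is selective for the ketone over the ester and the carbamate.

Step 13
Reactants: 20 the methylidene ester carbamate
Product: 21 5-(hydroxymethyl)-2-{[(1S,4aS,8aS)-5,5,8a-trimethyl-2-methylidenedecahydronaphthalen-1-yl]methyl}phenol
Conditions: LiAlH4, THF, 0 °C → reflux; Fieser work-up
Reagents that add atoms: none
Why: Hydride reduction turns the methyl ester into the hydroxymethyl group and cleaves the aryl carbamate to the phenol in one operation, the 1,1-disubstituted alkene being inert.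

Step 14
Reactants: 21 the phenol benzylic alcohol
Product: 23 5-(hydroxymethyl)-4,4-dimethoxy-2-{[(1S,4aS,8aS)-5,5,8a-trimethyl-2-methylidenedecahydronaphthalen-1-yl]methyl}cyclohexa-2,5-dien-1-one, via p-methoxyphenol 22 (not isolated)
Conditions: PhI(OAc)2 (2.2 equiv), MeOH, 0 °C
Reagents that add atoms: methanol, CO
Why: Oxidative dearomatisation with the trivalent iodine reagent (para methoxylation, then a second oxidation) gives the p-quinone monoketal with the ketone at the former phenol carbon, next to the terpenyl-bearing carbon.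

Step 15
Reactants: 23 the quinone monoketal
Product: 24 (1R,6S)-4-(hydroxymethyl)-5,5-dimethoxy-1-{[(1S,4aS,8aS)-5,5,8a-trimethyl-2-methylidenedecahydronaphthalen-1-yl]methyl}-7-oxabicyclo[4.1.0]hept-3-en-2-one
Conditions: Ph3COOH, NaN(SiMe3)2, L-(+)-diisopropyl tartrate, PhMe, −50 → −30 °C; NH4Cl quench
Reagents that add atoms: trityl hydroperoxide, OOC(c1ccccc1)(c1ccccc1)c1ccccc1
Why: Weitz–Scheffer-type nucleophilic epoxidation in its tartrate-mediated form: the peroxide anion adds to the unsubstituted β-carbon of the α-alkyl enone (the other β-carbon carries CH2OH and is blocked), and the sodium tartrate chelate of the CH2OH alkoxide delivers it to one face, so both epoxide centres are set by the reagent.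

Step 16
Reactants: 25 (R)-mevalonolactone
Product: 27 4-methoxybenzyl (R)-3,5-dihydroxy-3-methylpentanoate, via potassium mevalonate 26 (not isolated)
Conditions: KOH (1.0 equiv), H2O, rt; evaporate; 4-methoxybenzyl chloride, Bu4NI (cat.), DMF, rt
Reagents that add atoms: potassium hydroxide, [K+].[OH-]; 4-methoxybenzyl chloride, COc1ccc(CCl)cc1
Why: Saponification of the lactone and O-alkylation of the carboxylate leave the purchased tertiary carbinol centre untouched.

Step 17
Reactants: 27 4-methoxybenzyl (R)-mevalonate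
Product: 29 (R)-3-hydroxy-5-[(4-methoxybenzyl)oxy]-3-methyl-5-oxopentanoic acid, via aldehyde 28 (not isolated)
Conditions: TEMPO (0.2 equiv), PhI(OAc)2 (2.2 equiv), MeCN–H2O (pH 7 buffer), rt
Reagents that add atoms: water, O
Why: Oxoammonium (TEMPO) oxidation of the primary alcohol through the aldehyde hydrate gives the acid, so the former hydroxyethyl arm becomes the carboxyl to be esterified, which makes the HMG centre S in the target.

Step 18
Reactants: 24 the epoxy ketal alcohol; 29 the HMG half ester acid
Product: 30 1-({(1R,6S)-5,5-dimethoxy-2-oxo-1-{[(1S,4aS,8aS)-5,5,8a-trimethyl-2-methylidenedecahydronaphthalen-1-yl]methyl}-7-oxabicyclo[4.1.0]hept-3-en-4-yl}methyl) 5-(4-methoxybenzyl) (3S)-3-hydroxy-3-methylpentanedioate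
Conditions: EDC·HCl, DMAP (0.2 equiv), CH2Cl2, 0 °C → rt
Reagents that add atoms: none
Why: Steglich (carbodiimide/DMAP) esterification of the primary allylic alcohol, the tertiary hydroxyl being too hindered to compete.

Step 19
Reactants: 30 the protected diester
Product: 31 4'-oxomacrophorin D
Conditions: TFA–CH2Cl2 (1:9), anisole (5 equiv), H2O (5 equiv), 0 °C
Reagents that add atoms: water, O
Why: Acidolysis cleaves the 4-methoxybenzyl ester (benzylic cation trapped by anisole) and hydrolyses the dimethyl ketal to the second ketone, and the epoxy enedione and the exocyclic alkene are expected to tolerate brief cold dilute acid.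

## Compound list

1 | isobutyronitrile | CC(C)C#N | starting material
2 | 5-iodopent-1-yne | C#CCCCI | starting material
3 | lithiated isobutyronitrile | [Li]C(C)(C)C#N | intermediate (not isolated)
4 | 2,2-dimethylhept-6-ynenitrile | C#CCCCC(C)(C)C#N | intermediate
5 | N-(diisobutylaluminio)-2,2-dimethylhept-6-yn-1-imine | C#CCCCC(C)(C)C=N[Al](CC(C)C)CC(C)C | intermediate (not isolated)
6 | 2,2-dimethylhept-6-ynal | C#CCCCC(C)(C)C=O | intermediate
7 | 3,3-dimethyloct-1-en-7-yne | C#CCCCC(C)(C)C=C | intermediate
8 | dimethyl[(1E)-2,6,6-trimethylocta-1,7-dien-1-yl]alane | C[Al](C)/C=C(\C)CCCC(C)(C)C=C | intermediate (not isolated)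
9 | (E)-4,8,8-trimethyldeca-3,9-dien-2-one | CC(=O)/C=C(\C)CCCC(C)(C)C=C | intermediate
10 | (2E,8E)-4,4,8-trimethyl-10-oxoundeca-2,8-dienal | CC(=O)/C=C(\C)CCCC(C)(C)/C=C/C=O | intermediate
11 | (2E,8E)-10-[(tert-butyldimethylsilyl)oxy]-4,4,8-trimethylundeca-2,8,10-trienal | C=C(O[Si](C)(C)C(C)(C)C)/C=C(\C)CCCC(C)(C)/C=C/C=O | intermediate
12 | (1S,4aS,8aS)-3-[(tert-butyldimethylsilyl)oxy]-4a,8,8-trimethyl-1,2,4a,5,6,7,8,8a-octahydronaphthalene-1-carbaldehyde | O=C[C@H]1CC(O[Si](C)(C)C(C)(C)C)=C[C@@]2(C)CCCC(C)(C)[C@H]12 | intermediate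
13 | tert-butyldimethyl{[(4aS,8aS)-5,5,8a-trimethyl-3,4,4a,5,6,7,8,8a-octahydronaphthalen-2-yl]oxy}silane | C1CC(O[Si](C)(C)C(C)(C)C)=C[C@@]2(C)CCCC(C)(C)[C@H]12 | intermediate
14 | methyl 3-hydroxy-4-methylbenzoate | COC(=O)c1ccc(C)c(O)c1 | starting material
15 | methyl 3-[(diethylcarbamoyl)oxy]-4-methylbenzoate | CCN(CC)C(=O)Oc1cc(C(=O)OC)ccc1C | intermediate
16 | methyl 4-(bromomethyl)-3-[(diethylcarbamoyl)oxy]benzoate | CCN(CC)C(=O)Oc1cc(C(=O)OC)ccc1CBr | intermediate
17 | tris(dimethylamino)sulfonium (4aS,8aS)-5,5,8a-trimethyl-3,4,4a,5,6,7,8,8a-octahydronaphthalen-2-olate | C1CC([O-])=C[C@@]2(C)CCCC(C)(C)[C@H]12.CN(C)[S+](N(C)C)N(C)C | intermediate (not isolated)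
18 | methyl 3-[(diethylcarbamoyl)oxy]-4-{[(1S,4aS,8aS)-5,5,8a-trimethyl-2-oxodecahydronaphthalen-1-yl]methyl}benzoate (9α-benzyl epimer) | O=C1CC[C@H]2C(C)(C)CCC[C@]2(C)[C@@H]1Cc1ccc(C(=O)OC)cc1OC(=O)N(CC)CC | intermediate (not isolated)
19 | methyl 3-[(diethylcarbamoyl)oxy]-4-{[(1R,4aS,8aS)-5,5,8a-trimethyl-2-oxodecahydronaphthalen-1-yl]methyl}benzoate | O=C1CC[C@H]2C(C)(C)CCC[C@]2(C)[C@H]1Cc1ccc(C(=O)OC)cc1OC(=O)N(CC)CC | intermediate
20 | methyl 3-[(diethylcarbamoyl)oxy]-4-{[(1S,4aS,8aS)-5,5,8a-trimethyl-2-methylidenedecahydronaphthalen-1-yl]methyl}benzoate | C=C1CC[C@H]2C(C)(C)CCC[C@]2(C)[C@H]1Cc1ccc(C(=O)OC)cc1OC(=O)N(CC)CC | intermediate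
21 | 5-(hydroxymethyl)-2-{[(1S,4aS,8aS)-5,5,8a-trimethyl-2-methylidenedecahydronaphthalen-1-yl]methyl}phenol | C=C1CC[C@H]2C(C)(C)CCC[C@]2(C)[C@H]1Cc1ccc(CO)cc1O | intermediate
22 | 5-(hydroxymethyl)-4-methoxy-2-{[(1S,4aS,8aS)-5,5,8a-trimethyl-2-methylidenedecahydronaphthalen-1-yl]methyl}phenol | C=C1CC[C@H]2C(C)(C)CCC[C@]2(C)[C@H]1Cc1cc(OC)c(CO)cc1O | intermediate (not isolated)
23 | 5-(hydroxymethyl)-4,4-dimethoxy-2-{[(1S,4aS,8aS)-5,5,8a-trimethyl-2-methylidenedecahydronaphthalen-1-yl]methyl}cyclohexa-2,5-dien-1-one | C=C1CC[C@H]2C(C)(C)CCC[C@]2(C)[C@H]1CC1=CC(OC)(OC)C(CO)=CC1=O | intermediate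
24 | (1R,6S)-4-(hydroxymethyl)-5,5-dimethoxy-1-{[(1S,4aS,8aS)-5,5,8a-trimethyl-2-methylidenedecahydronaphthalen-1-yl]methyl}-7-oxabicyclo[4.1.0]hept-3-en-2-one | C=C1CC[C@H]2C(C)(C)CCC[C@]2(C)[C@H]1C[C@@]12O[C@@H]1C(OC)(OC)C(CO)=CC2=O | intermediate
25 | (R)-mevalonolactone | C[C@@]1(O)CCOC(=O)C1 | starting material
26 | potassium (R)-mevalonate | OCC[C@@](C)(O)CC(=O)[O-].[K+] | intermediate (not isolated)
27 | 4-methoxybenzyl (R)-3,5-dihydroxy-3-methylpentanoate | OCC[C@@](C)(O)CC(=O)OCc1ccc(OC)cc1 | intermediate
28 | 4-methoxybenzyl (R)-3-hydroxy-3-methyl-5-oxopentanoate | O=CC[C@@](C)(O)CC(=O)OCc1ccc(OC)cc1 | intermediate (not isolated)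
29 | (R)-3-hydroxy-5-[(4-methoxybenzyl)oxy]-3-methyl-5-oxopentanoic acid | OC(=O)C[C@@](C)(O)CC(=O)OCc1ccc(OC)cc1 | intermediate
30 | 1-({(1R,6S)-5,5-dimethoxy-2-oxo-1-{[(1S,4aS,8aS)-5,5,8a-trimethyl-2-methylidenedecahydronaphthalen-1-yl]methyl}-7-oxabicyclo[4.1.0]hept-3-en-4-yl}methyl) 5-(4-methoxybenzyl) (3S)-3-hydroxy-3-methylpentanedioate | C=C1CC[C@H]2C(C)(C)CCC[C@]2(C)[C@H]1C[C@@]12O[C@@H]1C(OC)(OC)C(COC(=O)C[C@@](C)(O)CC(=O)OCc1ccc(OC)cc1)=CC2=O | intermediate
31 | 4'-oxomacrophorin D | C=C1CC[C@H]2C(C)(C)CCC[C@]2(C)[C@H]1C[C@@]12O[C@@H]1C(=O)C(COC(=O)C[C@@](C)(O)CC(=O)O)=CC2=O | target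

## Step count and risks

Total step count: 19. Longest linear sequence: 15 steps (steps 1–8, 11–15, 18 and 19). Steps 9–10 and 16–17 make the two side fragments.

Steps most likely to fail:

**Step 7 (key cycloaddition).** The C5–C10 bond joins a carbon next to quaternary C4 to a fully substituted diene terminus. The catalysed reaction may therefore be slow enough for intermolecular Mukaiyama-type addition of the silyl enol ether to the bound enal, or an unselective background cycloaddition, to take over. Facial discrimination by the catalyst may also be incomplete. The fallback is an auxiliary-controlled cycloaddition under stoichiometric bidentate Lewis acid activation, setting out from dienone 9. Cross-metathesis with (S)-3-acryloyl-4-benzyloxazolidin-2-one (same ruthenium catalyst as step 5) gives the keto imide F1. TBSOTf/Et3N gives the silyloxy triene imide F2. Me2AlCl (1.4 equiv) in CH2Cl2 at −30 °C gives the trans-fused cycloadduct F3 through the chelated cationic aluminium imide, the benzyl group of the auxiliary screening one face of the enoyl unit (the auxiliary antipode being chosen for the C5 Si face). LiBH4/MeOH in THF removes the auxiliary reductively to give the primary alcohol F4. Dess–Martin periodinane (NaHCO3 buffer) then returns aldehyde 12, where the route is rejoined.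

**Step 15 (epoxidation).** Facial selectivity of peroxide delivery may be poor if the tartrate chelate is mismatched with the bulky decalin substituent on the α-carbon. Ring closure at the fully substituted α-carbon may also be slow, so that the peroxide adduct reverts. The fallback uses ion-pair control without a free hydroxyl, setting out from 23. TBSCl/imidazole gives the silyl ether F5. tBuOOH, aqueous NaOH and N-benzylcinchoninium or N-benzylcinchonidinium chloride (pseudo-enantiomer chosen for the 1R,6S epoxide configuration) in PhMe at 0 °C give the epoxy ketal silyl ether F6 by asymmetric phase-transfer nucleophilic epoxidation. Bu4NF/AcOH in THF then returns 24.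

**Step 11 (benzylation and C9 equilibration).** The fluoride-generated enolate may undergo O-benzylation or proton transfer at the hindered neopentyl C9, which would lose the regiocontrol and give C7 alkylation. Equilibration at C9 may also be incomplete. The fallback is aldol condensation and hydrogenation, setting out from 13. TiCl4-mediated Mukaiyama aldol addition to methyl 3-[(diethylcarbamoyl)oxy]-4-formylbenzoate F7 (from commercial methyl 4-formyl-3-hydroxybenzoate with Et2NCOCl/K2CO3) gives the aldol F8. TsOH in warm toluene dehydrates it to the benzylidene ketone F9. H2 over palladium on carbon (Pd/C) in EtOAc should add hydrogen to C9 from the α face, anti to the angular methyl, and so return ketone 19 with 9α-H.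

## Further compounds

F1 | step 7 | (S)-4-benzyl-3-[(2E,8E)-4,4,8-trimethyl-10-oxoundeca-2,8-dienoyl]oxazolidin-2-one | CC(=O)/C=C(\C)CCCC(C)(C)/C=C/C(=O)N1C(=O)OC[C@@H]1Cc1ccccc1
F2 | step 7 | (S)-4-benzyl-3-{(2E,8E)-10-[(tert-butyldimethylsilyl)oxy]-4,4,8-trimethylundeca-2,8,10-trienoyl}oxazolidin-2-one | C=C(O[Si](C)(C)C(C)(C)C)/C=C(\C)CCCC(C)(C)/C=C/C(=O)N1C(=O)OC[C@@H]1Cc1ccccc1
F3 | step 7 | (S)-4-benzyl-3-{[(1S,4aS,8aS)-3-[(tert-butyldimethylsilyl)oxy]-4a,8,8-trimethyl-1,2,4a,5,6,7,8,8a-octahydronaphthalen-1-yl]carbonyl}oxazolidin-2-one | O=C([C@H]1CC(O[Si](C)(C)C(C)(C)C)=C[C@@]2(C)CCCC(C)(C)[C@H]12)N1C(=O)OC[C@@H]1Cc1ccccc1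
F4 | step 7 | [(1S,4aS,8aS)-3-[(tert-butyldimethylsilyl)oxy]-4a,8,8-trimethyl-1,2,4a,5,6,7,8,8a-octahydronaphthalen-1-yl]methanol | OC[C@H]1CC(O[Si](C)(C)C(C)(C)C)=C[C@@]2(C)CCCC(C)(C)[C@H]12
F5 | step 15 | 5-{[(tert-butyldimethylsilyl)oxy]methyl}-4,4-dimethoxy-2-{[(1S,4aS,8aS)-5,5,8a-trimethyl-2-methylidenedecahydronaphthalen-1-yl]methyl}cyclohexa-2,5-dien-1-one | C=C1CC[C@H]2C(C)(C)CCC[C@]2(C)[C@H]1CC1=CC(OC)(OC)C(CO[Si](C)(C)C(C)(C)C)=CC1=O
F6 | step 15 | (1R,6S)-4-{[(tert-butyldimethylsilyl)oxy]methyl}-5,5-dimethoxy-1-{[(1S,4aS,8aS)-5,5,8a-trimethyl-2-methylidenedecahydronaphthalen-1-yl]methyl}-7-oxabicyclo[4.1.0]hept-3-en-2-one | C=C1CC[C@H]2C(C)(C)CCC[C@]2(C)[C@H]1C[C@@]12O[C@@H]1C(OC)(OC)C(CO[Si](C)(C)C(C)(C)C)=CC2=O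
F7 | step 11 | methyl 3-[(diethylcarbamoyl)oxy]-4-formylbenzoate | O=Cc1ccc(C(=O)OC)cc1OC(=O)N(CC)CC
F8 | step 11 | methyl 3-[(diethylcarbamoyl)oxy]-4-{hydroxy[(4aS,8aS)-5,5,8a-trimethyl-2-oxodecahydronaphthalen-1-yl]methyl}benzoate (diastereomer mixture) | O=C1CC[C@H]2C(C)(C)CCC[C@]2(C)C1C(O)c1ccc(C(=O)OC)cc1OC(=O)N(CC)CC
F9 | step 11 | methyl 3-[(diethylcarbamoyl)oxy]-4-{[(4aS,8aS)-5,5,8a-trimethyl-2-oxooctahydronaphthalen-1(2H)-ylidene]methyl}benzoate | O=C1CC[C@H]2C(C)(C)CCC[C@]2(C)C1=Cc1ccc(C(=O)OC)cc1OC(=O)N(CC)CC
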